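**Plan**
- The benzene ring is an ortho-hydroxyaryl ketone: acyl group on C1', a hydroxyl on the neighbouring C2', the second hydroxyl on C4'. This is the pattern left when an aryne with its triple bond between C1' and C2' inserts into the C–O bond of a carboxylic acid.
- Retrosynthesis: the C8–C9 and C9–C10 bonds of the dienone end are cut first (allylic chloride, CO, isobutenylstannane), and C8 is traced back to the E-methyl group of a prenyl terminus. The C1–C1' and C2'–O bonds are then cut together, giving a 3-silyl-4-alkoxy aryne and (R)-3,7-dimethyl-3-vinyloct-6-enoic acid.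
- The acid goes back to geraniol through SN2' alkynylation of its phosphate (C3–alkyne bond); the aryne precursor goes back to resorcinol through two ortho-silylations run in one flask.
- Forward: a five-step acid branch and a four-step triflate branch meet in the aryne insertion and no ring is formed. The chain is then extended at C8 by allylic oxidation, chlorination and carbonylative Stille coupling, and fluoride frees the phenols.
- Stereochemistry: the single stereocentre C3 (R) is set by the chiral carbene–copper catalyst in the allylic substitution and is not touched afterwards. The 6E geometry comes from the E-selective SeO2 oxidation and a coupling that retains it.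

Key step: step 10

Remark: the imidazolinium ligand of step 2 (1,2-diphenylethylenediamine backbone, one N-(2-sulfonatophenyl) and one N-(2,6-diisopropylphenyl) group) is taken in the antipode that sends the alkynyl group to the face of the E-phosphate leading to the S enyne, the mirror-image ligand serving if the sense proves opposite; C1 is the aryl ketone carbon and C1' the ring carbon that carries it.

**Step 1**
Reactants: 1 geraniol
Product: 2 diethyl geranyl phosphate
Conditions: ClP(O)(OEt)2, Et3N, DMAP (cat.), CH2Cl2, 0 °C → rt
Reagents that add atoms: diethyl chlorophosphate, CCOP(=O)(Cl)OCC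
Why: O-phosphorylation of the primary allylic alcohol under mild base should give the E-allylic phosphate, the leaving group needed for copper-catalysed SN2' substitution, without touching either double bond.

**Step 2**
Reactants: 2 diethyl geranyl phosphate; 3 ethynyltrimethylsilane
Product: 5 (S)-(3,7-dimethyl-3-vinyloct-6-en-1-yn-1-yl)trimethylsilane, via diisobutyl[(trimethylsilyl)ethynyl]aluminium 4 (not isolated)
Conditions: 3, i-Bu2AlH, Et3N (5 mol %), hexanes, 0 °C → rt; then 2, CuCl2·2H2O (2 mol %), chiral sulfonate-bearing imidazolinium salt (2.5 mol %), THF, −30 °C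
Reagents that add atoms: diisobutylaluminium hydride, CC(C)C[AlH]CC(C)C (its aluminium and isobutyl groups are found in intermediate 4 only; nothing of it stays in 5)
Why: Amine-catalysed alumination of the alkyne C–H gives alane 4, and in this enantioselective copper-catalysed allylic substitution the carbene–copper complex (the divalent copper salt is reduced in the flask to monovalent copper) should deliver the alkynyl group SN2' to C3 of the E-phosphate, the chiral sulfonate-bridged carbene choosing the alkene face and so setting the quaternary centre, as precedented for alkynylalanes and trisubstituted E-allylic phosphates.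

**Step 3**
Reactants: 5 (S)-(3,7-dimethyl-3-vinyloct-6-en-1-yn-1-yl)trimethylsilane
Product: 6 (S)-3,7-dimethyl-3-vinyloct-6-en-1-yne
Conditions: K2CO3, MeOH, rt
Reagents that add atoms: none
Why: Base-mediated protodesilylation of the silylalkyne (methanolysis of the alkynyl C–Si bond) should free the terminal alkyne, and the quaternary centre has no acidic hydrogen.

**Step 4**
Reactants: 6 (S)-3,7-dimethyl-3-vinyloct-6-en-1-yne
Product: 7 (R)-3,7-dimethyl-3-vinyloct-6-enal
Conditions: CpRu(MeCN)3PF6 (5 mol %), 5,5'-bis(trifluoromethyl)-2,2'-bipyridine (5 mol %), NMP/H2O 4:1, 25 → 50 °C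
Reagents that add atoms: water, O
Why: Ruthenium-catalysed anti-Markovnikov alkyne hydration runs through a ruthenium vinylidene that only a terminal alkyne can form, so oxygen should go to the terminal carbon while the vinyl and trisubstituted alkenes stay untouched (the descriptor changes from S to R only because the priorities change).

**Step 5**
Reactants: 7 (R)-3,7-dimethyl-3-vinyloct-6-enal
Product: 8 (R)-3,7-dimethyl-3-vinyloct-6-enoic acid
Conditions: NaClO2, NaH2PO4, 2-methylbut-2-ene (excess), t-BuOH/H2O, 0 °C → rt
Reagents that add atoms: sodium chlorite, [Na+].[O-]Cl=O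
Why: Pinnick oxidation should convert the aldehyde to the acid under buffered conditions, with the scavenger alkene taking up the hypochlorous acid that would otherwise attack the trisubstituted double bond.

**Step 6**
Reactants: 9 resorcinol
Product: 10 3-(methoxymethoxy)phenol
Conditions: resorcinol (3 equiv), MOMCl (1 equiv), i-Pr2NEt, MeCN, 0 °C → rt
Reagents that add atoms: chloromethyl methyl ether, COCCl
Why: O-alkylation of the phenol (MOM protection) with the diol in excess should favour the mono-ether, and unreacted resorcinol is washed out with water.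

**Step 7**
Reactants: 10 3-(methoxymethoxy)phenol
Product: 11 3-(methoxymethoxy)phenyl isopropylcarbamate
Conditions: i-PrNCO, Et3N (cat.), CH2Cl2, rt
Reagents that add atoms: isopropyl isocyanate, CC(C)N=C=O
Why: Base-catalysed addition of the phenol to the isocyanate (carbamoylation) should give the N-isopropyl O-aryl carbamate, a strong director for ortho-lithiation that is later removed under mild base.

**Step 8**
Reactants: 11 3-(methoxymethoxy)phenyl isopropylcarbamate
Product: 17 3-(methoxymethoxy)-2-(triethylsilyl)-6-(trimethylsilyl)phenyl isopropylcarbamate, via N-silyl carbamate 12 (not isolated), via C2 aryllithium 13 (not isolated), via N-silyl 2-triethylsilyl carbamate 14 (not isolated), via C6 aryllithium 15 (not isolated), via N-silyl disilyl carbamate 16 (not isolated)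
Conditions: TMSOTf, TMEDA, Et2O, 0 °C → rt; n-BuLi (2.2 equiv), TMEDA, −78 °C; Et3SiCl (1.1 equiv), −78 °C → rt; n-BuLi (1.3 equiv), −78 °C; Me3SiCl (excess), −78 °C → rt; aq. NH4Cl/MeOH work-up
Reagents that add atoms: chlorotriethylsilane, CC[Si](Cl)(CC)CC; chlorotrimethylsilane, C[Si](C)(C)Cl; trimethylsilyl trifluoromethanesulfonate, C[Si](C)(C)OS(=O)(=O)C(F)(F)F (nitrogen silyl group of 12 to 16 only); n-butyllithium, [Li]CCCC (lithium of 13 and 15 only)
Why: Two directed ortho-metalations are run in one flask on the N-silylated carbamate (the N–H must be masked, or base would expel the phenoxide): the first lithiation should go to C2 between the two oxygen directors and is trapped with a near-stoichiometric amount of Et3SiCl so that none is left over, the N-silyl carbamate 14 still in the flask is then lithiated at C6, the only position left beside the carbamate, which directs more strongly than the MOM ether, and trapped with Me3SiCl, and the work-up hydrolyses the N–Si bond.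

**Step 9**
Reactants: 17 3-(methoxymethoxy)-2-(triethylsilyl)-6-(trimethylsilyl)phenyl isopropylcarbamate
Product: 19 3-(methoxymethoxy)-2-(triethylsilyl)-6-(trimethylsilyl)phenyl trifluoromethanesulfonate, via free phenol 18 (not isolated)
Conditions: Et2NH, DBU, MeCN, 40 °C; then PhNTf2, rt → 40 °C
Reagents that add atoms: N-phenylbis(trifluoromethanesulfonimide), O=S(=O)(N(c1ccccc1)S(=O)(=O)C(F)(F)F)C(F)(F)F
Why: E1cB cleavage of the N-monoalkyl carbamate (DBU removes the N–H, the phenoxide leaves, diethylamine traps the isocyanate) followed by O-triflation in the same flask is the established route to ortho-silylaryl triflates, and the mild base should leave both C–Si bonds and the MOM ether intact.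

**Step 10**
Reactants: 8 (R)-3,7-dimethyl-3-vinyloct-6-enoic acid; 19 3-(methoxymethoxy)-2-(triethylsilyl)-6-(trimethylsilyl)phenyl trifluoromethanesulfonate
Product: 21 (R)-1-[2-hydroxy-4-(methoxymethoxy)-3-(triethylsilyl)phenyl]-3,7-dimethyl-3-vinyloct-6-en-1-one, via 4-(methoxymethoxy)-3-(triethylsilyl)benzyne 20 (not isolated)
Conditions: 8 (1.0 equiv), 19 (1.3 equiv), CsF (3 equiv), THF, 125 °C (sealed tube)
Reagents that add atoms: none
Why: Fluoride attacks the less hindered trimethylsilyl group of 19, triflate leaves and aryne 20 (triple bond C1'–C2') results; the caesium carboxylate of 8 adds through oxygen to C2', the aryl anion formed at C1' attacks the ester carbonyl just made, and the four-membered hemiketal alkoxide opens to the C1' ketone and the C2' phenoxide, which is protonated on work-up. The closest known reaction type is the insertion of arynes from ortho-silylaryl triflates into the C–O bond of carboxylic acids to give ortho-hydroxyaryl ketones, joined here with the known ortho-directing effect of a 3-silyl group in aryne additions. The only ring closed is the transient benzoxete, formed 4-exo-trig and opened again at once, so no ring is left in 21. No stereocentre is created, and C3, which bears no hydrogen and lies two atoms from the reacting carboxyl carbon, is not touched. Two selectivities are needed: fluoride must take the trimethylsilyl and not the triethylsilyl group, which the smaller size of the former should secure, and the carboxylate must add to C2' and not C1', which the electropositive triethylsilyl group on C3' should secure by distorting the aryne so that C2' is the flatter, more electrophilic carbon and charge grows at C1', an effect expected to outweigh the weak opposite inductive pull of the C4' oxygen and the bulk of the silyl group toward a small oxygen nucleophile. The high temperature favours acyl transfer over protonation of the aryl anion, which would stop at the aryl ester.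

**Step 11**
Reactants: 21 (R)-1-[2-hydroxy-4-(methoxymethoxy)-3-(triethylsilyl)phenyl]-3,7-dimethyl-3-vinyloct-6-en-1-one
Product: 22 (R)-1-(2,4-dihydroxyphenyl)-3,7-dimethyl-3-vinyloct-6-en-1-one
Conditions: HCl (1 M in MeOH), 25 → 40 °C
Reagents that add atoms: none
Why: Acid-mediated ipso-protodesilylation (electrophilic aromatic substitution at C3', ortho to two oxygens and meta to the acyl group) should run together with acetal exchange of the MOM ether, while dilute acid at low temperature spares the trisubstituted alkene.

**Step 12**
Reactants: 22 (R)-1-(2,4-dihydroxyphenyl)-3,7-dimethyl-3-vinyloct-6-en-1-one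
Product: 23 (R)-1-[2,4-bis(tert-butyldimethylsilyloxy)phenyl]-3,7-dimethyl-3-vinyloct-6-en-1-one
Conditions: TBSCl (3 equiv), imidazole, DMAP (cat.), DMF, 25 → 40 °C
Reagents that add atoms: tert-butyldimethylsilyl chloride, CC(C)(C)[Si](C)(C)Cl
Why: Imidazole-promoted O-silylation of both phenols, the hydrogen-bonded C2' one included, masks them against oxidation and palladium-allyl O-alkylation and lets the last deprotection be done with buffered fluoride instead of acid.

**Step 13**
Reactants: 23 (R)-1-[2,4-bis(tert-butyldimethylsilyloxy)phenyl]-3,7-dimethyl-3-vinyloct-6-en-1-one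
Product: 24 (3R,6E)-1-[2,4-bis(tert-butyldimethylsilyloxy)phenyl]-8-hydroxy-3,7-dimethyl-3-vinyloct-6-en-1-one
Conditions: SeO2 (0.5 equiv), t-BuOOH, salicylic acid (10 mol %), CH2Cl2, 0 °C → rt, stopped at partial conversion with recovery of 23
Reagents that add atoms: selenium dioxide, O=[Se]=O (oxygen donor), turned over by tert-butyl hydroperoxide, CC(C)(C)OO
Why: SeO2 allylic oxidation (ene reaction, then [2,3]-sigmatropic shift) should functionalise the E-methyl group of the trisubstituted alkene and give the 6E allylic alcohol, since the vinyl group has no allylic hydrogen and the ketone α-methylene reacts far more slowly at room temperature.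

**Step 14**
Reactants: 24 (3R,6E)-1-[2,4-bis(tert-butyldimethylsilyloxy)phenyl]-8-hydroxy-3,7-dimethyl-3-vinyloct-6-en-1-one
Product: 25 (3R,6E)-1-[2,4-bis(tert-butyldimethylsilyloxy)phenyl]-8-chloro-3,7-dimethyl-3-vinyloct-6-en-1-one
Conditions: NCS, Me2S, CH2Cl2, −20 → 0 °C
Reagents that add atoms: N-chlorosuccinimide, O=C1CCC(=O)N1Cl
Why: Corey–Kim chlorination (alkoxysulfonium formation, then SN2 attack of chloride at the primary carbon) should give the primary allylic chloride without allylic shift or loss of the E geometry, under conditions that leave the ketone and the silyl ethers alone.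

**Step 15**
Reactants: 26 1-bromo-2-methylprop-1-ene
Product: 28 tributyl(2-methylprop-1-en-1-yl)stannane, via (2-methylprop-1-en-1-yl)magnesium bromide 27 (not isolated)
Conditions: Mg, THF, reflux; then Bu3SnCl, 0 °C → rt
Reagents that add atoms: tributyltin chloride, CCCC[Sn](Cl)(CCCC)CCCC; magnesium, [Mg] (in intermediate 27 only)
Why: Grignard formation from the vinyl bromide and transmetalation to tin (substitution at tin) is the standard way to an alkenylstannane.

**Step 16**
Reactants: 25 (3R,6E)-1-[2,4-bis(tert-butyldimethylsilyloxy)phenyl]-8-chloro-3,7-dimethyl-3-vinyloct-6-en-1-one; 28 tributyl(2-methylprop-1-en-1-yl)stannane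
Product: 29 (3R,6E)-1-[2,4-bis(tert-butyldimethylsilyloxy)phenyl]-3,7,11-trimethyl-3-vinyldodeca-6,10-diene-1,9-dione
Conditions: CO (3 atm), Pd2(dba)3 (2.5 mol %), PPh3 (10 mol %), THF, 50 °C
Reagents that add atoms: carbon monoxide, [C-]#[O+]
Why: In this carbonylative Stille coupling zerovalent palladium adds oxidatively to the allylic chloride, CO inserts at the primary allyl terminus, the alkenyl group is transferred from tin and reductive elimination should give the allyl vinyl ketone with the 6E geometry kept, the neutral medium keeping the β,γ-double bond out of conjugation.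

**Step 17**
Reactants: 29 (3R,6E)-1-[2,4-bis(tert-butyldimethylsilyloxy)phenyl]-3,7,11-trimethyl-3-vinyldodeca-6,10-diene-1,9-dione
Product: 30 (3R,6E)-1-(2,4-dihydroxyphenyl)-3,7,11-trimethyl-3-vinyldodeca-6,10-diene-1,9-dione (CNP0208188.1)
Conditions: Bu4NF, AcOH (1:1), THF, 0 °C
Reagents that add atoms: none
Why: Fluoride-mediated cleavage of the two aryl silyl ethers is fast at low temperature, and the acetic acid buffer protonates the phenoxides at once, so the β,γ-unsaturated ketone should neither move into conjugation nor lose its 6E geometry.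

**Compound list**
1 | geraniol | OC/C=C(\C)CCC=C(C)C | starting material
2 | diethyl geranyl phosphate | CCOP(=O)(OCC)OC/C=C(\C)CCC=C(C)C | intermediate
3 | ethynyltrimethylsilane | C#C[Si](C)(C)C | starting material
4 | diisobutyl[(trimethylsilyl)ethynyl]aluminium | CC(C)C[Al](CC(C)C)C#C[Si](C)(C)C | intermediate
5 | (S)-(3,7-dimethyl-3-vinyloct-6-en-1-yn-1-yl)trimethylsilane | C=C[C@](C)(CCC=C(C)C)C#C[Si](C)(C)C | intermediate
6 | (S)-3,7-dimethyl-3-vinyloct-6-en-1-yne | C=C[C@](C)(CCC=C(C)C)C#C | intermediate
7 | (R)-3,7-dimethyl-3-vinyloct-6-enal | C=C[C@](C)(CCC=C(C)C)CC=O | intermediate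
8 | (R)-3,7-dimethyl-3-vinyloct-6-enoic acid | C=C[C@](C)(CCC=C(C)C)CC(=O)O | intermediate
9 | resorcinol | Oc1cccc(O)c1 | starting material
10 | 3-(methoxymethoxy)phenol | COCOc1cccc(O)c1 | intermediate
11 | 3-(methoxymethoxy)phenyl isopropylcarbamate | COCOc1cccc(OC(=O)NC(C)C)c1 | intermediate
12 | 3-(methoxymethoxy)phenyl isopropyl(trimethylsilyl)carbamate | COCOc1cccc(OC(=O)N(C(C)C)[Si](C)(C)C)c1 | intermediate
13 | {2-[isopropyl(trimethylsilyl)carbamoyloxy]-6-(methoxymethoxy)phenyl}lithium | COCOc1cccc(OC(=O)N(C(C)C)[Si](C)(C)C)c1[Li] | intermediate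
14 | 3-(methoxymethoxy)-2-(triethylsilyl)phenyl isopropyl(trimethylsilyl)carbamate | COCOc1cccc(OC(=O)N(C(C)C)[Si](C)(C)C)c1[Si](CC)(CC)CC | intermediate
15 | {2-[isopropyl(trimethylsilyl)carbamoyloxy]-4-(methoxymethoxy)-3-(triethylsilyl)phenyl}lithium | COCOc1ccc([Li])c(OC(=O)N(C(C)C)[Si](C)(C)C)c1[Si](CC)(CC)CC | intermediate
16 | 3-(methoxymethoxy)-2-(triethylsilyl)-6-(trimethylsilyl)phenyl isopropyl(trimethylsilyl)carbamate | COCOc1ccc([Si](C)(C)C)c(OC(=O)N(C(C)C)[Si](C)(C)C)c1[Si](CC)(CC)CC | intermediate
17 | 3-(methoxymethoxy)-2-(triethylsilyl)-6-(trimethylsilyl)phenyl isopropylcarbamate | COCOc1ccc([Si](C)(C)C)c(OC(=O)NC(C)C)c1[Si](CC)(CC)CC | intermediate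
18 | 3-(methoxymethoxy)-2-(triethylsilyl)-6-(trimethylsilyl)phenol | COCOc1ccc([Si](C)(C)C)c(O)c1[Si](CC)(CC)CC | intermediate
19 | 3-(methoxymethoxy)-2-(triethylsilyl)-6-(trimethylsilyl)phenyl trifluoromethanesulfonate | COCOc1ccc([Si](C)(C)C)c(OS(=O)(=O)C(F)(F)F)c1[Si](CC)(CC)CC | intermediate
20 | 4-(methoxymethoxy)-3-(triethylsilyl)benzyne | COCOC1=C([Si](CC)(CC)CC)C#CC=C1 | intermediate
21 | (R)-1-[2-hydroxy-4-(methoxymethoxy)-3-(triethylsilyl)phenyl]-3,7-dimethyl-3-vinyloct-6-en-1-one | C=C[C@](C)(CCC=C(C)C)CC(=O)c1ccc(OCOC)c([Si](CC)(CC)CC)c1O | intermediate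
22 | (R)-1-(2,4-dihydroxyphenyl)-3,7-dimethyl-3-vinyloct-6-en-1-one | C=C[C@](C)(CCC=C(C)C)CC(=O)c1ccc(O)cc1O | intermediate
23 | (R)-1-[2,4-bis(tert-butyldimethylsilyloxy)phenyl]-3,7-dimethyl-3-vinyloct-6-en-1-one | C=C[C@](C)(CCC=C(C)C)CC(=O)c1ccc(O[Si](C)(C)C(C)(C)C)cc1O[Si](C)(C)C(C)(C)C | intermediate
24 | (3R,6E)-1-[2,4-bis(tert-butyldimethylsilyloxy)phenyl]-8-hydroxy-3,7-dimethyl-3-vinyloct-6-en-1-one | C=C[C@](C)(CC/C=C(\C)CO)CC(=O)c1ccc(O[Si](C)(C)C(C)(C)C)cc1O[Si](C)(C)C(C)(C)C | intermediate
25 | (3R,6E)-1-[2,4-bis(tert-butyldimethylsilyloxy)phenyl]-8-chloro-3,7-dimethyl-3-vinyloct-6-en-1-one | C=C[C@](C)(CC/C=C(\C)CCl)CC(=O)c1ccc(O[Si](C)(C)C(C)(C)C)cc1O[Si](C)(C)C(C)(C)C | intermediate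
26 | 1-bromo-2-methylprop-1-ene | CC(C)=CBr | starting material
27 | (2-methylprop-1-en-1-yl)magnesium bromide | CC(C)=C[Mg]Br | intermediate
28 | tributyl(2-methylprop-1-en-1-yl)stannane | CC(C)=C[Sn](CCCC)(CCCC)CCCC | intermediate
29 | (3R,6E)-1-[2,4-bis(tert-butyldimethylsilyloxy)phenyl]-3,7,11-trimethyl-3-vinyldodeca-6,10-diene-1,9-dione | C=C[C@](C)(CC/C=C(\C)CC(=O)C=C(C)C)CC(=O)c1ccc(O[Si](C)(C)C(C)(C)C)cc1O[Si](C)(C)C(C)(C)C | intermediate
30 | (3R,6E)-1-(2,4-dihydroxyphenyl)-3,7,11-trimethyl-3-vinyldodeca-6,10-diene-1,9-dione | C=C[C@](C)(CC/C=C(\C)CC(=O)C=C(C)C)CC(=O)c1ccc(O)cc1O | target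

**Step count**
Total: 17 steps. Longest linear sequence: 12 steps (steps 1 to 5, 10 to 14, 16 and 17 from geraniol; the resorcinol branch, steps 6 to 9 and then 10 to 14, 16 and 17, has 11).

**Steps most likely to fail**

1. Step 10. The carboxylate may add to the wrong aryne carbon if the C4' oxygen or the bulk of the triethylsilyl group outweighs the distortion caused by silicon. Fluoride may also attack the triethylsilyl group and give the isomeric aryne, or the aryl anion may be protonated before acyl transfer so that the reaction stops at the aryl ester. The fallback sets out from aldehyde 7 and gives up the aryne for aryllithium addition. Purchased 4-bromoresorcinol is protected with MOMCl and i-Pr2NEt to 1-bromo-2,4-bis(methoxymethoxy)benzene F1. Bromine–lithium exchange with n-BuLi in THF at −78 °C gives [2,4-bis(methoxymethoxy)phenyl]lithium F2, which adds to 7 to give (3R)-1-[2,4-bis(methoxymethoxy)phenyl]-3,7-dimethyl-3-vinyloct-6-en-1-ol F3 as a mixture of C1 epimers. Dess–Martin oxidation gives (R)-1-[2,4-bis(methoxymethoxy)phenyl]-3,7-dimethyl-3-vinyloct-6-en-1-one F4, and methanolic HCl removes both MOM ethers. The fallback comes back to the route at compound 22.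

2. Step 16. The allyl and alkenyl groups may couple directly without uptake of CO, bond formation may occur at the tertiary allyl terminus, or the C6 double bond may move into conjugation with the new ketone. The fallback sets out from chloride 25 and builds the enone by rearrangement instead of carbonylation. Copper-mediated coupling with 2-methylbut-3-yn-2-ol (CuI, K2CO3, NaI, DMF, rt) gives (3R,6E)-1-[2,4-bis(tert-butyldimethylsilyloxy)phenyl]-11-hydroxy-3,7,11-trimethyl-3-vinyldodec-6-en-9-yn-1-one F5. Gold-catalysed Meyer–Schuster rearrangement of the tertiary propargylic alcohol (Ph3PAuNTf2, MeOH, toluene, rt) then gives the β,β-dimethyl enone. The fallback comes back to the route at compound 29.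

3. Step 4. Vinylidene formation may be slow at an alkyne that sits on a quaternary carbon, and the nearby vinyl group may bind the ruthenium catalyst. The fallback sets out from enyne 6 and replaces hydration by hydroboration and oxidation. Copper-catalysed hydroboration (CuCl, NaOt-Bu, Xantphos, B2pin2, MeOH, THF, rt) gives 2-[(1E,3S)-3,7-dimethyl-3-vinylocta-1,6-dien-1-yl]-4,4,5,5-tetramethyl-1,3,2-dioxaborolane F6, and oxidation of the C–B bond with NaBO3·4H2O in THF/H2O gives the enol and hence the aldehyde. The fallback comes back to the route at compound 7.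

**Further compounds**
F1 | step 10 | 1-bromo-2,4-bis(methoxymethoxy)benzene | COCOc1ccc(Br)c(OCOC)c1
F2 | step 10 | [2,4-bis(methoxymethoxy)phenyl]lithium | [Li]c1ccc(OCOC)cc1OCOC
F3 | step 10 | (3R)-1-[2,4-bis(methoxymethoxy)phenyl]-3,7-dimethyl-3-vinyloct-6-en-1-ol (C1 epimers) | C=C[C@](C)(CCC=C(C)C)CC(O)c1ccc(OCOC)cc1OCOC
F4 | step 10 | (R)-1-[2,4-bis(methoxymethoxy)phenyl]-3,7-dimethyl-3-vinyloct-6-en-1-one | C=C[C@](C)(CCC=C(C)C)CC(=O)c1ccc(OCOC)cc1OCOC
F5 | step 16 | (3R,6E)-1-[2,4-bis(tert-butyldimethylsilyloxy)phenyl]-11-hydroxy-3,7,11-trimethyl-3-vinyldodec-6-en-9-yn-1-one | C=C[C@](C)(CC/C=C(\C)CC#CC(C)(C)O)CC(=O)c1ccc(O[Si](C)(C)C(C)(C)C)cc1O[Si](C)(C)C(C)(C)C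
F6 | step 4 | 2-[(1E,3S)-3,7-dimethyl-3-vinylocta-1,6-dien-1-yl]-4,4,5,5-tetramethyl-1,3,2-dioxaborolane | C=C[C@](C)(CCC=C(C)C)/C=C/B1OC(C)(C)C(C)(C)O1
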